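**Flat in time.** Time does little in the earlier runs: from 0.200 min to 2.50 min the north-east readings of Z wander between 72% and 79%, and the east run is as flat. The east run charged 0.49 M of Q on 0.24 M of Z, yet Z stands at a mean of 52.5% with L at 39.0%. Counting the rest of the lost Z as J, the adducts hold 27.4% of the Q charged in the east run, and the remainder is reckoned as E.

in all of them: Z 0.24 M

|  | Q | remark | time |
|---|---|---|---|
| north-east | 0.21 M | run made earlier |  |
| east | 0.49 M | run made earlier |  |
| amber | 0.650 M |  | 2.5 min |
| violet | 0.430 M |  | 2.5 min |
| teal | 0.290 M |  | 2.5 min |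

| run | time / min | L / % | Z / % |
|---|---|---|---|
| north-east | 0.200 | 23 | 79 |
| north-east | 0.333 | 20 | 76 |
| north-east | 0.500 | 22 | 79 |
| north-east | 0.667 | 20 | 73 |
| north-east | 1.00 | 20 | 77 |
| north-east | 1.50 | 23 | 77 |
| north-east | 2.50 | 21 | 72 |
| east | 0.333 | 37 | 53 |
| east | 0.667 | 35 | 52 |
| east | 1.00 | 40 | 55 |
| east | 1.33 | 40 | 52 |
| east | 2.00 | 42 | 53 |
| east | 2.50 | 40 | 50 |

(scatter of a reading: 2 percentage points)

- percent here means Z units held: one D counts as two
- what was read earlier has a scatter of 2 percentage points, one standard deviation
- steps that have been proposed: Z + Q -> L; Q + L -> J; 2 Z -> D; Q -> E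

* which of the two there is more of at the end, amber (J / L)
* which of the two there is more of at the end, violet (J / L)
* which of the two there is more of at the end, teal (J / L)
* how much L is there at the end, in percent of the Z charged: amber
* how much L is there at the end, in percent of the Z charged: violet
* how much L is there at the end, in percent of the Z charged: teal

**Dose rule.** Each Z sees a fading Q, a pseudo-first-order loss, so the logarithm of charged Z over Z left measures the dose received. In the east run the adducts take less Q than E is reckoned to, so Q fades roughly by its own first-order clock, and the bench rule follows: at a fixed charge of Z, dose goes with the Q charged. The north-east mean of 76.1% gives 1.30 M⁻¹ and the east mean gives 1.32 M⁻¹. Their mean, 1.31 M⁻¹, is the dose per molar of Q charged. Z should then end at 42.8% in amber, 57.0% in violet and 68.5% in teal.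

**Two ends.** At small dose L equals the Z lost; at large dose L is eaten into J. A selectivity factor of 0.5, second addition over first, joins the ends: L = 2(√Z − Z), with J = (1 − √Z)². This gives 39.9% for the east run against the 39.0% read. My reckoning is L 45.3% and J 12.0% in amber, L 37.0% and J 6.00% in violet, L 28.6% and J 2.97% in teal.

**The border.** By this reckoning, with Z charged at 0.24 M, more Q gives more L up to a charge of 1.06 M, which is 1.63 times the amber charge; there Z has fallen to a quarter.

**The forecast.** It has more L than J in amber, violet and teal (L, L, L) with L at 46%, 37% and 28%, holding that “Conversion roughly scales with Q charged”; its amber and teal differ from mine by 0.70 percentage points and 0.60 points.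

**The flask.** L ends at 45.8% in amber, 36.6% in violet and 27.8% in teal, more than J in each .

    Z + Q → L (k = 0.240 M⁻¹ s⁻¹)
    Q + L → J (k = 0.110 M⁻¹ s⁻¹)
    2 Z → D (k = 9.50 × 10⁻⁴ M⁻¹ s⁻¹)
    Q → E (k = 0.140 s⁻¹)

Left until 25.0 min, amber still holds L at 45.8%. Amber's Z of 42.6% at 1.25 min is a dose per molar of 1.31 M⁻¹. Carried to a neighbour of amber charged with 1.1 M of Q, 1.31 M⁻¹ gives Z 23.7% and L 50.0%; that flask ends with Z at 23% and L at 51.6%.

The readings are calculated with constants of no real substance, noise included.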